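**Strategy.** The tetrahydrofuran ring (O1, C2, C3, C4, C5) is not closed around its substituents. Instead the C3–CH2O bond is disconnected together with a 1,3-transposition of the exocyclic C4=CH–aryl alkene. A [2,3]-Wittig–Still rearrangement of a stannylmethyl ether forms that bond, sets C3 trans to the C2 aryl group and fixes the benzylidene geometry (aryl cis to C3) in one operation, by chirality transfer from a sacrificial benzylic carbinol. The precursor is a (2R)-2-aryl-2,5-dihydrofuran whose C4 carries an (S)-aryl(stannylmethoxy)methyl group. Both of its stereocentres come from one C2-symmetric (S,S)-1,4-diarylbut-2-yne-1,4-diol. The feature exploited is the allylic 1,3-relationship between C3 and the C4 benzylidene carbon.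

Key step: step 9

Remark: Ar = 3-methoxy-4-(triisopropylsilyloxy)phenyl (TIPS = Si(i-Pr)3); in the discussion all furan intermediates carry the ring locants of the target (O1, C2 aryl, C3, C4, C5), the benzylidene carbon is C6 and the hydroxymethyl carbon on C3 is C7, whereas names in the compound list use IUPAC numbering.

Assumption: in step 4 the aryl group acts as the large and the alkynyl group as the small substituent of each ketone, as in the steric model of the Midland reduction.

**Step 1**
Reactants: 1 vanillin
Product: 2 3-methoxy-4-(triisopropylsilyloxy)benzaldehyde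
Conditions: TIPSCl, imidazole, DMF, rt
Reagents that add atoms: triisopropylsilyl chloride, CC(C)[Si](Cl)(C(C)C)C(C)C
Why: Silyl ether formation at the phenol; the TIPS ether should withstand the Grignard, hydride, alkoxide and organolithium steps and be removable with buffered fluoride at the end.

**Step 2**
Reactants: 2 3-methoxy-4-(triisopropylsilyloxy)benzaldehyde (2 equiv), 3 acetylene
Product: 5 1,4-di-Ar-but-2-yne-1,4-diol (mixture of racemic and meso forms), via ethynediylbis(magnesium bromide) 4 (not isolated)
Conditions: HC≡CH, EtMgBr (2 equiv), THF, 0 °C to rt; then 2, 0 °C to rt; aq NH4Cl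
Reagents that add atoms: none
Why: Twofold acetylide (Grignard) addition to the aldehyde should give the symmetrical ynediol; the carbinol centres form without control, which does not matter because step 3 removes them.

**Step 3**
Reactants: 5 1,4-di-Ar-but-2-yne-1,4-diol
Product: 6 1,4-di-Ar-but-2-yne-1,4-dione
Conditions: activated MnO2 (excess), CH2Cl2, rt
Reagents that add atoms: none
Why: Manganese dioxide oxidation of benzylic, propargylic alcohols should give the diaroylacetylene and converge both diastereomers of 5 into one achiral compound.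

**Step 4**
Reactants: 6 1,4-di-Ar-but-2-yne-1,4-dione
Product: 7 (1S,4S)-1,4-di-Ar-but-2-yne-1,4-diol
Conditions: (S)-Alpine-Borane (3 equiv), THF (concentrated), rt; then HOCH2CH2NH2, Et2O
Reagents that add atoms: none
Why: Midland reduction of an alkynyl ketone: the β-hydride of the pinanyl group is transferred in a six-membered boat transition state with the slender alkynyl group next to the pinane methyl, so each carbonyl should give the (S)-carbinol, the double reduction should raise the enantiomeric purity of the C2-symmetric diol, and the minor meso isomer should be removable by crystallisation or chromatography.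

**Step 5**
Reactants: 7 (1S,4S)-1,4-di-Ar-but-2-yne-1,4-diol
Product: 9 (1S,2Z,4R)-2-iodo-1,4-di-Ar-but-2-ene-1,4-diol, via cyclic sodium alkenylalanate 8 (not isolated)
Conditions: Red-Al (3.5 equiv), THF, 0 °C to rt; then I2, THF, −78 to 0 °C; aq Rochelle salt
Reagents that add atoms: iodine, II
Why: Alkoxide-directed anti-hydroalumination of a propargylic alcohol followed by iodinolysis with retention places hydride on one alkyne carbon and aluminium, then iodine, on the other inside a five-membered oxa-alumina ring, so iodine should end up cis to the far carbinol carbon; the C2 symmetry of 7 makes both alkyne carbons equivalent and no stereocentre is touched (the descriptor change at C4 is only a priority change).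

**Step 6**
Reactants: 9 (1S,2Z,4R)-2-iodo-1,4-di-Ar-but-2-ene-1,4-diol, 10 (tributylstannyl)methanol
Product: 11 (1S,2E,4R)-2-(hydroxymethyl)-1,4-di-Ar-but-2-ene-1,4-diol
Conditions: Pd(PPh3)4 (cat.), 1,4-dioxane, 90 °C
Reagents that add atoms: none
Why: Stille cross-coupling should transfer the hydroxymethyl group to the alkenyl iodide with retention of alkene geometry, which places CH2OH cis to the C4 carbinol, and free hydroxyl groups are tolerated.

**Step 7**
Reactants: 11 (1S,2E,4R)-2-(hydroxymethyl)-1,4-di-Ar-but-2-ene-1,4-diol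
Product: 13 (S)-Ar[(5R)-5-Ar-2,5-dihydrofuran-3-yl]methanol, via primary allylic tosylate 12 (not isolated)
Conditions: NaH, N-tosylimidazole (1.0 equiv), THF, 0 °C to rt
Reagents that add atoms: none
Why: Cyclodehydration by selective sulfonylation of the primary allylic alkoxide and 5-exo-tet Williamson displacement by the cis-disposed secondary alkoxide should close the 2,5-dihydrofuran; the C–O bonds at both stereocentres stay intact and the other carbinol could only close a four-membered ring.

**Step 8**
Reactants: 13 (S)-Ar[(5R)-5-Ar-2,5-dihydrofuran-3-yl]methanol, 14 tributyl(iodomethyl)stannane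
Product: 15 tributyl({(S)-Ar[(5R)-5-Ar-2,5-dihydrofuran-3-yl]methoxy}methyl)stannane
Conditions: KH, THF, 0 °C; then 14, 0 °C to rt
Reagents that add atoms: none
Why: Williamson etherification of the potassium alkoxide with the iodomethylstannane is the standard entry to Still's stannylmethyl ethers and involves no stereocentre.

**Step 9**
Reactants: 15 tributyl({(S)-Ar[(5R)-5-Ar-2,5-dihydrofuran-3-yl]methoxy}methyl)stannane
Product: 17 {(2R,3S,4E)-2-Ar-4-(Ar-methylidene)oxolan-3-yl}methanol, via lithiomethyl ether 16 (not isolated)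
Conditions: n-BuLi (1.2 equiv), THF, −78 °C, then to −40 °C; H2O
Reagents that add atoms: none
Why: Tin–lithium exchange gives the unstabilised α-alkoxymethyllithium 16, which undergoes a concerted suprafacial [2,3]-sigmatropic shift through a five-membered envelope transition state in which C7 bonds to C3, the C3=C4 π bond moves to C4=C6 and the C6–O bond breaks. The closest known reaction type is the Wittig–Still rearrangement of secondary allylic stannylmethyl ethers that carry a substituent on the central allyl carbon, which gives trisubstituted alkenes with the carbinol substituent cis to the carbon that receives CH2OH. No ring is closed: the oxygen heterocycle is already in place and only its endocyclic alkene is transposed to the exocyclic position. The new C3 stereocentre is controlled by 1,3-chirality transfer from the (S)-configured C6 (oxygen and the new C–C bond on the same face) and by the C2 aryl group, which shields the opposite face, so both elements deliver C7 trans to the C2 aryl group (a matched case that follows from the C2-symmetric origin of 7). The alkene geometry is controlled by allylic strain in the envelope: the C6 aryl group avoids the C5 methylene on the central carbon C4 and lies on the side of the C3–H bond, which leaves it cis to C3 as in the target. The step needs [2,3] over [1,2] selectivity, which the unstabilised carbanion at −78 °C should secure, and it needs this pairing of face and geometry, which the (2R,6S) relationship in 15 should secure.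

**Step 10**
Reactants: 17 {(2R,3S,4E)-2-Ar-4-(Ar-methylidene)oxolan-3-yl}methanol, 18 4-hydroxybenzoic acid
Product: 19 {(2R,3S,4E)-2-Ar-4-(Ar-methylidene)oxolan-3-yl}methyl 4-hydroxybenzoate
Conditions: PPh3, DIAD, THF, 0 °C to rt
Reagents that add atoms: none
Why: Mitsunobu esterification, in which the carboxylic acid (far more acidic than the phenol) is the pronucleophile that displaces the activated primary alcohol, so the ester should form without phenol protection and without touching a stereocentre.

**Step 11**
Reactants: 19 {(2R,3S,4E)-2-Ar-4-(Ar-methylidene)oxolan-3-yl}methyl 4-hydroxybenzoate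
Product: 20 agastenol
Conditions: TBAF, AcOH, THF, 0 °C
Reagents that add atoms: none
Why: Fluoride-mediated cleavage of both aryl silyl ethers under acetic acid buffering should spare the benzoate ester, the styrene and the sensitive p-hydroxybenzylic ether, and it leaves C2, C3 and the alkene geometry untouched.

**Compound list**

1 | vanillin | COc1cc(C=O)ccc1O | starting material
2 | 3-methoxy-4-(triisopropylsilyloxy)benzaldehyde | COc1cc(C=O)ccc1O[Si](C(C)C)(C(C)C)C(C)C | intermediate
3 | acetylene | C#C | starting material
4 | ethynediylbis(magnesium bromide) | Br[Mg]C#C[Mg]Br | intermediate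
5 | 1,4-di-Ar-but-2-yne-1,4-diol, racemic plus meso | OC(c1ccc(O[Si](C(C)C)(C(C)C)C(C)C)c(OC)c1)C#CC(O)c1ccc(O[Si](C(C)C)(C(C)C)C(C)C)c(OC)c1 | intermediate
6 | 1,4-di-Ar-but-2-yne-1,4-dione | O=C(c1ccc(O[Si](C(C)C)(C(C)C)C(C)C)c(OC)c1)C#CC(=O)c1ccc(O[Si](C(C)C)(C(C)C)C(C)C)c(OC)c1 | intermediate
7 | (1S,4S)-1,4-di-Ar-but-2-yne-1,4-diol | O[C@@H](c1ccc(O[Si](C(C)C)(C(C)C)C(C)C)c(OC)c1)C#C[C@H](c1ccc(O[Si](C(C)C)(C(C)C)C(C)C)c(OC)c1)O | intermediate
8 | cyclic sodium alkenylalanate from anti-hydroalumination of 7 (idealised monomer: 1,2-oxaaluminol-2-uide with two 2-methoxyethoxy groups on Al, disodium salt) | [Na+].[Na+].COCCO[Al-]1(OCCOC)O[C@@H](c2ccc(O[Si](C(C)C)(C(C)C)C(C)C)c(OC)c2)C=C1[C@H](c1ccc(O[Si](C(C)C)(C(C)C)C(C)C)c(OC)c1)[O-] | intermediate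
9 | (1S,2Z,4R)-2-iodo-1,4-di-Ar-but-2-ene-1,4-diol | O[C@@H](c1ccc(O[Si](C(C)C)(C(C)C)C(C)C)c(OC)c1)/C(I)=C/[C@H](c1ccc(O[Si](C(C)C)(C(C)C)C(C)C)c(OC)c1)O | intermediate
10 | (tributylstannyl)methanol | CCCC[Sn](CCCC)(CCCC)CO | starting material
11 | (1S,2E,4R)-2-(hydroxymethyl)-1,4-di-Ar-but-2-ene-1,4-diol | O[C@@H](c1ccc(O[Si](C(C)C)(C(C)C)C(C)C)c(OC)c1)/C(CO)=C/[C@H](c1ccc(O[Si](C(C)C)(C(C)C)C(C)C)c(OC)c1)O | intermediate
12 | primary mono-tosylate of 11, (2E,3S)-3-hydroxy-2-[(2R)-2-hydroxy-2-Ar-ethylidene]-3-Ar-propyl 4-methylbenzenesulfonate | O[C@@H](c1ccc(O[Si](C(C)C)(C(C)C)C(C)C)c(OC)c1)/C(COS(=O)(=O)c1ccc(C)cc1)=C/[C@H](c1ccc(O[Si](C(C)C)(C(C)C)C(C)C)c(OC)c1)O | intermediate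
13 | (S)-Ar[(5R)-5-Ar-2,5-dihydrofuran-3-yl]methanol | O[C@@H](c1ccc(O[Si](C(C)C)(C(C)C)C(C)C)c(OC)c1)C1=C[C@H](c2ccc(O[Si](C(C)C)(C(C)C)C(C)C)c(OC)c2)OC1 | intermediate
14 | tributyl(iodomethyl)stannane | CCCC[Sn](CCCC)(CCCC)CI | starting material
15 | tributyl({(S)-Ar[(5R)-5-Ar-2,5-dihydrofuran-3-yl]methoxy}methyl)stannane | CCCC[Sn](CCCC)(CCCC)CO[C@@H](c1ccc(O[Si](C(C)C)(C(C)C)C(C)C)c(OC)c1)C1=C[C@H](c2ccc(O[Si](C(C)C)(C(C)C)C(C)C)c(OC)c2)OC1 | intermediate
16 | ({(S)-Ar[(5R)-5-Ar-2,5-dihydrofuran-3-yl]methoxy}methyl)lithium | [Li]CO[C@@H](c1ccc(O[Si](C(C)C)(C(C)C)C(C)C)c(OC)c1)C1=C[C@H](c2ccc(O[Si](C(C)C)(C(C)C)C(C)C)c(OC)c2)OC1 | intermediate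
17 | {(2R,3S,4E)-2-Ar-4-(Ar-methylidene)oxolan-3-yl}methanol | COc1cc(/C=C2/CO[C@@H](c3ccc(O[Si](C(C)C)(C(C)C)C(C)C)c(OC)c3)[C@@H]2CO)ccc1O[Si](C(C)C)(C(C)C)C(C)C | intermediate
18 | 4-hydroxybenzoic acid | OC(=O)c1ccc(O)cc1 | starting material
19 | {(2R,3S,4E)-2-Ar-4-(Ar-methylidene)oxolan-3-yl}methyl 4-hydroxybenzoate | COc1cc(/C=C2/CO[C@@H](c3ccc(O[Si](C(C)C)(C(C)C)C(C)C)c(OC)c3)[C@@H]2COC(=O)c2ccc(O)cc2)ccc1O[Si](C(C)C)(C(C)C)C(C)C | intermediate
20 | agastenol, {(2R,3S,4E)-2-(4-hydroxy-3-methoxyphenyl)-4-[(4-hydroxy-3-methoxyphenyl)methylidene]oxolan-3-yl}methyl 4-hydroxybenzoate | COc1cc(/C=C2/CO[C@@H](c3ccc(O)c(OC)c3)[C@@H]2COC(=O)c2ccc(O)cc2)ccc1O | target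

**Step count and risks**

Total step count: 11. Longest linear sequence: 11 steps (1 to 20).

Steps most likely to fail:

1. Step 9. The lithiomethyl ether may partly follow the dissociative [1,2]-pathway, or the pairing of face and alkene geometry may erode if the envelope preference is weaker than expected. Fallback: setting out from 13, the alcohol would be converted with phenyl isocyanate into the N-phenylcarbamate F1. Copper-mediated syn-SN2′ substitution of the N-lithiated carbamate with (isopropoxydimethylsilyl)methylmagnesium chloride (n-BuLi, CuI, THF) would deliver the carbon nucleophile to C3 on the face of the leaving group and give the silylmethyl compound F2 with the same C3 configuration and alkene geometry. Tamao oxidation (H2O2, KHCO3, THF/MeOH) would then return to the route at 17.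

2. Step 4. Hydride transfer may discriminate poorly between the aryl and the alkynyl group, or slow reduction may allow dehydroboration and unselective reduction by 9-BBN. Fallback: setting out from 5, lipase-catalysed kinetic resolution (Candida antarctica lipase B, vinyl acetate, toluene) should acylate the (S)-carbinol centres (aryl as large, alkynyl as medium group in the Kazlauskas model). This would give the (1S,4S)-diacetate F3, separable from the meso monoacetate and the unreacted (R,R)-diol. Mild methanolysis (K2CO3, MeOH, 0 °C) would return to the route at 7.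

3. Step 6. Transmetallation of the sp3 hydroxymethyl group to the hindered alkenylpalladium may be slow, so that protodeiodination competes. Fallback: setting out from 9, palladium-catalysed carbonylative lactonisation (CO 1 atm, PdCl2(PPh3)2, K2CO3, THF) onto the cis C4 hydroxyl would give the butenolide F4; base and temperature would be kept low to avoid epimerisation at its γ-carbon. DIBAL reduction (CH2Cl2, −78 to 0 °C) of the lactone to the Z-ene-1,4-diol would return to the route at 11.

**Further compounds**

F1 | step 9 | (S)-Ar[(5R)-5-Ar-2,5-dihydrofuran-3-yl]methyl N-phenylcarbamate | O=C(Nc1ccccc1)O[C@@H](c1ccc(O[Si](C(C)C)(C(C)C)C(C)C)c(OC)c1)C1=C[C@H](c2ccc(O[Si](C(C)C)(C(C)C)C(C)C)c(OC)c2)OC1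
F2 | step 9 | (2R,3R,4E)-2-Ar-4-(Ar-methylidene)-3-{[isopropoxy(dimethyl)silyl]methyl}oxolane | COc1cc(/C=C2/CO[C@@H](c3ccc(O[Si](C(C)C)(C(C)C)C(C)C)c(OC)c3)[C@@H]2C[Si](C)(C)OC(C)C)ccc1O[Si](C(C)C)(C(C)C)C(C)C
F3 | step 4 | (1S,4S)-1,4-di-Ar-but-2-yne-1,4-diyl diacetate | CC(=O)O[C@@H](c1ccc(O[Si](C(C)C)(C(C)C)C(C)C)c(OC)c1)C#C[C@H](c1ccc(O[Si](C(C)C)(C(C)C)C(C)C)c(OC)c1)OC(C)=O
F4 | step 6 | (5R)-5-Ar-3-[(S)-Ar(hydroxy)methyl]furan-2(5H)-one | O[C@@H](c1ccc(O[Si](C(C)C)(C(C)C)C(C)C)c(OC)c1)C1=C[C@H](c2ccc(O[Si](C(C)C)(C(C)C)C(C)C)c(OC)c2)OC1=O
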